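## Retrosynthetic overview

1. The plan rests on one feature: in this 8-(piperidin-2-yl)-5,7-dihydroxyflavone the piperidine carbons C3' to C6' carry no substituent, so the C4'–C5' bond can be cut as an alkene between an allyl arm on C2' and an allyl arm on nitrogen (ring-closing metathesis).
2. Late stage: O-demethylation at C5 and C7; pyranone ring C from a phenol by O-vinylation with ethyl phenylpropiolate (O1–C2) and intramolecular Friedel–Crafts acylation (C4–C4a); N-CH3 by reduction of the Boc carbonyl.
3. The diene comes from 2-(benzyloxy)-4,6-dimethoxybenzaldehyde by sulfinamide-controlled allylation of its aldimine (sets C2' as R), N-Boc protection and N-allylation.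
4. Ring order: ring A is bought with the aldehyde, the piperidine is closed in step 7, ring C in step 11; the phenyl ring B arrives with the propiolate.

Key step: step 7

Assumption: the zinc Barbier allylation of the N-sulfinyl aldimine is taken to follow the usual metal-bridged chair model, so that the (S)-sulfinyl group directs allyl to the Re face and gives the (R)-amine; should the two ortho-alkoxy groups reverse this sense, (R)-2-methylpropane-2-sulfinamide is used in the same steps.

## Route

Step 1
Reactants: 1 2-hydroxy-4,6-dimethoxybenzaldehyde; 2 benzyl bromide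
Product: 3 2-(benzyloxy)-4,6-dimethoxybenzaldehyde
Conditions: K2CO3, DMF, 50 °C
Reagents that add atoms: none
Why: Williamson ether synthesis on the acidic chelated ortho-phenol; benzyl is chosen because the later hydrogenation removes it while it saturates the ring alkene.

Step 2
Reactants: 3 2-(benzyloxy)-4,6-dimethoxybenzaldehyde; 4 (S)-2-methylpropane-2-sulfinamide
Product: 5 (S,E)-N-[2-(benzyloxy)-4,6-dimethoxybenzylidene]-2-methylpropane-2-sulfinamide
Conditions: Ti(OEt)4 (2 equiv), THF, 65 °C
Reagents that add atoms: none
Why: Ti(OEt)4-mediated condensation of an aldehyde with a sulfinamide, in which titanium activates the hindered, electron-rich carbonyl and takes up the water, so the E-aldimine should form without touching the sulfur stereocenter.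

Step 3
Reactants: 5 (S,E)-N-[2-(benzyloxy)-4,6-dimethoxybenzylidene]-2-methylpropane-2-sulfinamide; 6 allyl bromide
Product: 8 (S)-N-{(R)-1-[2-(benzyloxy)-4,6-dimethoxyphenyl]but-3-en-1-yl}-2-methylpropane-2-sulfinamide, via allylzinc bromide 7 (not isolated)
Conditions: activated Zn dust, THF, 0 °C to rt; then H2O
Reagents that add atoms: none
Why: Barbier allylation of an N-tert-butanesulfinyl aldimine, in which the (S)-sulfinyl group held in a zinc-bridged six-membered chair transition state leaves only the Re face of C=N (N > aryl > H) open, so the new benzylic center should form as R under auxiliary control.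

Step 4
Reactants: 8 (S)-N-{(R)-1-[2-(benzyloxy)-4,6-dimethoxyphenyl]but-3-en-1-yl}-2-methylpropane-2-sulfinamide
Product: 10 (R)-1-[2-(benzyloxy)-4,6-dimethoxyphenyl]but-3-en-1-amine, via amine hydrochloride 9 (not isolated)
Conditions: HCl (4 M in dioxane, 2 equiv), MeOH, 0 °C, 30 min; then aq NaOH
Reagents that add atoms: none
Why: acid methanolysis of the sulfinamide S–N bond (standard auxiliary removal), which at 0 °C should be much faster than ionization of the electron-rich benzylic C–N bond, so the stereocenter is kept.

Step 5
Reactants: 10 (R)-1-[2-(benzyloxy)-4,6-dimethoxyphenyl]but-3-en-1-amine; 11 di-tert-butyl dicarbonate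
Product: 12 tert-butyl {(R)-1-[2-(benzyloxy)-4,6-dimethoxyphenyl]but-3-en-1-yl}carbamate
Conditions: CH2Cl2, rt
Reagents that add atoms: none
Why: N-Boc protection (carbamate formation) of a primary amine, which needs no base and gives the group that later serves both as the metathesis-compatible nitrogen mask and as the source of the N-methyl carbon.

Step 6
Reactants: 12 tert-butyl {(R)-1-[2-(benzyloxy)-4,6-dimethoxyphenyl]but-3-en-1-yl}carbamate; 6 allyl bromide
Product: 13 tert-butyl allyl{(R)-1-[2-(benzyloxy)-4,6-dimethoxyphenyl]but-3-en-1-yl}carbamate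
Conditions: NaH, DMF, 0 °C to rt
Reagents that add atoms: none
Why: N-alkylation of a carbamate anion by SN2 displacement on the reactive allylic bromide; the benzylic C–H is not acidic enough to be touched by NaH.

Step 7
Reactants: 13 tert-butyl allyl{(R)-1-[2-(benzyloxy)-4,6-dimethoxyphenyl]but-3-en-1-yl}carbamate
Product: 14 tert-butyl (R)-2-[2-(benzyloxy)-4,6-dimethoxyphenyl]-3,6-dihydropyridine-1(2H)-carboxylate
Conditions: second-generation Grubbs catalyst RuCl2(=CHPh)(PCy3)(H2IMes) (5 mol %), CH2Cl2 (0.01 M), 40 °C
Reagents that add atoms: none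
Why: Olefin metathesis by [2+2] cycloaddition and cycloreversion: the ruthenium benzylidene exchanges with one terminal alkene (most likely the less hindered N-allyl arm), the new alkylidene adds across the second terminal alkene to a ruthenacyclobutane, and cycloreversion gives the C4'=C5' bond and a ruthenium methylidene, with ethylene leaving the solution. The closest known reaction type is the ring-closing metathesis of N-allyl N-homoallyl carbamates to N-Boc-1,2,3,6-tetrahydropyridines. The piperidine is closed as a six-membered ring by joining the two internal allyl carbons (C4' to C5'), the double bond being endocyclic and necessarily cis. No stereocenter is formed, and C2', set in step 3, has no bond broken and stays R. The step needs ring closure to outrun intermolecular metathesis and alkene migration: the carbamate removes the basicity of nitrogen, its allylic strain against the aryl-bearing C2' turns the two allyl arms toward each other, and the dilution together with loss of ethylene does the rest. The benzyl ether, the methyl ethers and the arene are inert to the catalyst.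

Step 8
Reactants: 14 tert-butyl (R)-2-[2-(benzyloxy)-4,6-dimethoxyphenyl]-3,6-dihydropyridine-1(2H)-carboxylate
Product: 15 tert-butyl (R)-2-(2-hydroxy-4,6-dimethoxyphenyl)piperidine-1-carboxylate
Conditions: H2 (1 atm), Pd/C (10 wt %), EtOAc/MeOH, rt
Reagents that add atoms: none
Why: catalytic hydrogenation of the ring alkene combined with hydrogenolysis of the benzyl ether, while the carbamate keeps the benzylic C2'–N bond from hydrogenolysis.

Step 9
Reactants: 15 tert-butyl (R)-2-(2-hydroxy-4,6-dimethoxyphenyl)piperidine-1-carboxylate
Product: 16 (R)-3,5-dimethoxy-2-(1-methylpiperidin-2-yl)phenol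
Conditions: LiAlH4 (4 equiv), THF, reflux; then H2O/aq NaOH work-up, pH 8–9
Reagents that add atoms: none
Why: hydride reduction of a carbamate to an N-methylamine, in which the Boc carbonyl carbon becomes the N-CH3 group, so deprotection and methylation happen in one operation and no formaldehyde meets the electron-rich free phenol.

Step 10
Reactants: 16 (R)-3,5-dimethoxy-2-(1-methylpiperidin-2-yl)phenol; 17 ethyl 3-phenylpropiolate
Product: 18 ethyl (Z)-3-{3,5-dimethoxy-2-[(R)-1-methylpiperidin-2-yl]phenoxy}-3-phenylacrylate
Conditions: K2CO3 (0.2 equiv), DMF, 80 °C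
Reagents that add atoms: none
Why: base-catalysed oxa-Michael addition of the phenoxide to the β-carbon of the alkynoate (first half of the Ruhemann flavone synthesis), expected mainly as the Z enol ether by anti addition, any E isomer being equilibrated by the acid of step 11.

Step 11
Reactants: 18 ethyl (Z)-3-{3,5-dimethoxy-2-[(R)-1-methylpiperidin-2-yl]phenoxy}-3-phenylacrylate
Product: 19 5,7-dimethoxy-8-[(R)-1-methylpiperidin-2-yl]-2-phenyl-4H-chromen-4-one
Conditions: Eaton's reagent (P2O5 in MeSO3H), 50 °C; then ice, aq NaOH to pH 9
Reagents that add atoms: none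
Why: intramolecular Friedel–Crafts acylation (Ruhemann-type chromone closure) in which the acylium formed from the ester can reach only the one free position ortho to the aryloxy oxygen, a carbon activated by two further oxygen substituents, while the protonated amine stays bound to C2'.

Step 12
Reactants: 19 5,7-dimethoxy-8-[(R)-1-methylpiperidin-2-yl]-2-phenyl-4H-chromen-4-one
Product: 20 5,7-dihydroxy-8-[(R)-1-methylpiperidin-2-yl]-2-phenyl-4H-chromen-4-one
Conditions: BBr3 (6 equiv), CH2Cl2, −78 °C to rt; then H2O, aq NaHCO3 to pH 7–8
Reagents that add atoms: none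
Why: Lewis-acid O-demethylation of aryl methyl ethers, expected to cleave the carbonyl-chelated 5-OMe first and the 7-OMe on warming, at a temperature low enough that the boron-complexed amine does not leave C2'.

## Compound list

1 | 2-hydroxy-4,6-dimethoxybenzaldehyde | COc1cc(O)c(C=O)c(OC)c1 | starting material
2 | benzyl bromide | BrCc1ccccc1 | starting material
3 | 2-(benzyloxy)-4,6-dimethoxybenzaldehyde | COc1cc(OC)c(C=O)c(OCc2ccccc2)c1 | intermediate
4 | (S)-2-methylpropane-2-sulfinamide | CC(C)(C)[S@](=O)N | starting material
5 | (S,E)-N-[2-(benzyloxy)-4,6-dimethoxybenzylidene]-2-methylpropane-2-sulfinamide | CC(C)(C)[S@](=O)/N=C/c1c(OC)cc(OC)cc1OCc1ccccc1 | intermediate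
6 | allyl bromide | C=CCBr | starting material
7 | allylzinc bromide | C=CC[Zn]Br | intermediate (formed in the flask, not isolated)
8 | (S)-N-{(R)-1-[2-(benzyloxy)-4,6-dimethoxyphenyl]but-3-en-1-yl}-2-methylpropane-2-sulfinamide | CC(C)(C)[S@](=O)N[C@H](CC=C)c1c(OC)cc(OC)cc1OCc1ccccc1 | intermediate
9 | (R)-1-[2-(benzyloxy)-4,6-dimethoxyphenyl]but-3-en-1-aminium chloride | [Cl-].[NH3+][C@H](CC=C)c1c(OC)cc(OC)cc1OCc1ccccc1 | intermediate (not isolated)
10 | (R)-1-[2-(benzyloxy)-4,6-dimethoxyphenyl]but-3-en-1-amine | N[C@H](CC=C)c1c(OC)cc(OC)cc1OCc1ccccc1 | intermediate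
11 | di-tert-butyl dicarbonate | CC(C)(C)OC(=O)OC(=O)OC(C)(C)C | starting material
12 | tert-butyl {(R)-1-[2-(benzyloxy)-4,6-dimethoxyphenyl]but-3-en-1-yl}carbamate | CC(C)(C)OC(=O)N[C@H](CC=C)c1c(OC)cc(OC)cc1OCc1ccccc1 | intermediate
13 | tert-butyl allyl{(R)-1-[2-(benzyloxy)-4,6-dimethoxyphenyl]but-3-en-1-yl}carbamate | C=CCN(C(=O)OC(C)(C)C)[C@H](CC=C)c1c(OC)cc(OC)cc1OCc1ccccc1 | intermediate
14 | tert-butyl (R)-2-[2-(benzyloxy)-4,6-dimethoxyphenyl]-3,6-dihydropyridine-1(2H)-carboxylate | CC(C)(C)OC(=O)N1CC=CC[C@@H]1c1c(OC)cc(OC)cc1OCc1ccccc1 | intermediate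
15 | tert-butyl (R)-2-(2-hydroxy-4,6-dimethoxyphenyl)piperidine-1-carboxylate | CC(C)(C)OC(=O)N1CCCC[C@@H]1c1c(OC)cc(OC)cc1O | intermediate
16 | (R)-3,5-dimethoxy-2-(1-methylpiperidin-2-yl)phenol | CN1CCCC[C@@H]1c1c(OC)cc(OC)cc1O | intermediate
17 | ethyl 3-phenylpropiolate | CCOC(=O)C#Cc1ccccc1 | starting material
18 | ethyl (Z)-3-{3,5-dimethoxy-2-[(R)-1-methylpiperidin-2-yl]phenoxy}-3-phenylacrylate | CN1CCCC[C@@H]1c1c(OC)cc(OC)cc1O/C(=C\C(=O)OCC)c1ccccc1 | intermediate
19 | 5,7-dimethoxy-8-[(R)-1-methylpiperidin-2-yl]-2-phenyl-4H-chromen-4-one | CN1CCCC[C@@H]1c1c(OC)cc(OC)c2c(=O)cc(-c3ccccc3)oc12 | intermediate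
20 | 5,7-dihydroxy-8-[(R)-1-methylpiperidin-2-yl]-2-phenyl-4H-chromen-4-one | CN1CCCC[C@@H]1c1c(O)cc(O)c2c(=O)cc(-c3ccccc3)oc12 | target

## Step count and risks

Total steps: 12. Longest linear sequence: 12 steps, from aldehyde 1 to target 20.

Steps most likely to fail:

**Step 11 (closure of ring C).** The ester may be slow to ionize to the acylium, traces of water may hydrolyse the enol ether back to the phenol, and long exposure to hot acid may ionize the benzylic C2'–N bond and erode the configuration. The fallback builds ring C with the carbonyl first. It sets out from phenol 16 and replaces steps 10 and 11. Ac2O with BF3·OEt2 (O-acetylation, then boron-chelate-directed Fries shift to the free position ortho to the hydroxyl) should give 1-{2-hydroxy-4,6-dimethoxy-3-[(R)-1-methylpiperidin-2-yl]phenyl}ethan-1-one F1. Claisen condensation of its enolate with methyl benzoate (NaH, DMF) should give 1-{2-hydroxy-4,6-dimethoxy-3-[(R)-1-methylpiperidin-2-yl]phenyl}-3-phenylpropane-1,3-dione F2. Cyclodehydration (AcOH, catalytic H2SO4, 60 °C) then closes the pyranone and comes back to the route at flavone 19.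

**Step 3 (allylation that sets C2').** Zinc may be chelated by the two ortho ether oxygens, which would lower or invert the facial selectivity, and addition to the hindered, electron-rich imine may be slow. The fallback replaces auxiliary control by reagent control. It sets out from aldehyde 3 and skips steps 2 to 4. LiN(SiMe3)2 in THF should convert 3 into (E)-1-[2-(benzyloxy)-4,6-dimethoxyphenyl]-N-(trimethylsilyl)methanimine F3. Allylboration with B-allyldiisopinocampheylborane and one equivalent of MeOH at −78 °C, followed by acid–base extraction, should give the primary amine directly. The antipode of the borane made from (−)-α-pinene is used, since by the sense known for aldehydes it delivers allyl to the Re face. The fallback comes back to the route at amine 10.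

**Step 9 (Boc to N-methyl).** Reduction of the hindered carbamate next to an aluminium phenoxide may stall at the N-formyl stage, or the carbamate may be cleaved to the N–H piperidine instead of being reduced. The fallback separates deprotection from methylation and does both before the phenol is freed. It sets out from 14 and replaces steps 8 and 9. TMSOTf with 2,6-lutidine in CH2Cl2, then MeOH, should remove the Boc group under non-protic conditions to give (R)-2-[2-(benzyloxy)-4,6-dimethoxyphenyl]-1,2,3,6-tetrahydropyridine F4. Reductive amination with aqueous formaldehyde and NaBH(OAc)3 should give (R)-2-[2-(benzyloxy)-4,6-dimethoxyphenyl]-1-methyl-1,2,3,6-tetrahydropyridine F5; the arene is still fully etherified at this point, so formaldehyde should not attack the ring. Hydrogenation (H2, Pd/C, MeOH) then saturates the alkene and removes the benzyl group, and comes back to the route at phenol 16.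

## Further compounds

F1 | step 11 | 1-{2-hydroxy-4,6-dimethoxy-3-[(R)-1-methylpiperidin-2-yl]phenyl}ethan-1-one | CN1CCCC[C@@H]1c1c(OC)cc(OC)c(C(C)=O)c1O
F2 | step 11 | 1-{2-hydroxy-4,6-dimethoxy-3-[(R)-1-methylpiperidin-2-yl]phenyl}-3-phenylpropane-1,3-dione | CN1CCCC[C@@H]1c1c(OC)cc(OC)c(C(=O)CC(=O)c2ccccc2)c1O
F3 | step 3 | (E)-1-[2-(benzyloxy)-4,6-dimethoxyphenyl]-N-(trimethylsilyl)methanimine | COc1cc(OC)c(/C=N/[Si](C)(C)C)c(OCc2ccccc2)c1
F4 | step 9 | (R)-2-[2-(benzyloxy)-4,6-dimethoxyphenyl]-1,2,3,6-tetrahydropyridine | N1CC=CC[C@@H]1c1c(OC)cc(OC)cc1OCc1ccccc1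
F5 | step 9 | (R)-2-[2-(benzyloxy)-4,6-dimethoxyphenyl]-1-methyl-1,2,3,6-tetrahydropyridine | CN1CC=CC[C@@H]1c1c(OC)cc(OC)cc1OCc1ccccc1
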